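# Proposed synthesis of (1S,4S,5R,8S)-4-(4-hydroxy-3,5-dimethoxyphenyl)-8-(4-hydroxy-3-methoxyphenyl)-3,7-dioxabicyclo[3.3.0]octan-2-one

## Numbering used throughout

**Core atoms** (3,7-dioxabicyclo[3.3.0]octan-2-one): C1 is the ring-fusion carbon α to the carbonyl, C2 the carbonyl, O3, C4 the syringyl-bearing carbon, C5 the second ring-fusion carbon, C6 the CH2, O7, and C8 the guaiacyl-bearing carbon. Ring A is the tetrahydrofuran (C1, C5, C6, O7, C8). Ring B is the lactone (C1, C2, O3, C4, C5).

**Compounds:**
- 1: 4-benzyloxy-3-methoxybenzaldehyde
- 2: dibenzyl malonate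
- 3: benzylidene malonate
- 4: racemic 2-vinyloxirane
- 5: 2,4-trans vinyl tetrahydrofuran diester
- 6: ozonide (not isolated)
- 7: aldehyde
- 8: 4-bromo-2,6-dimethoxyphenol
- 9: its benzyl ether
- 10: arylmagnesium bromide (not isolated)
- 11: carbinol (both epimers)
- 12: aryl ketone
- 13: lithium alkoxide (not isolated)
- 14: bicyclic lactone benzyl ester
- 15: lactone acid with free phenols
- 16: lactone enol (not isolated)
- 17: target

## Analysis of the target

Compound 17 is a furofuranone lignan: a cis-fused 3,7-dioxabicyclo[3.3.0]octan-2-one. Ring A carries a 4-hydroxy-3-methoxyphenyl (guaiacyl) group at C8, and ring B carries a 4-hydroxy-3,5-dimethoxyphenyl (syringyl) group at C4.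

The four stereocentres C8, C1, C5 and C4 are contiguous, with configuration (1S,4S,5R,8S). H1 and H5 are cis, and both aryl groups lie on the convex face, so H8 is trans to H1 and H4 is trans to H5. Seen from ring A, the C8 aryl group is trans to the C5–C4 bond.

The sensitive sites are the two benzylic C–O bonds, C8–O7 (ether) and C4–O3 (lactone). Each is para to an oxygen donor, so both can ionise under acid and both can be hydrogenolysed. The lactone also has an enolisable C1–H, and its enolate can expel O7 from C8. The free phenols are easily oxidised.

The synthesis is hard for two reasons. The two aryl groups differ and sit on different rings, so no symmetry can be used. The exo and endo arrangements at the benzylic carbons differ little in energy, so C8 and C4 must be set kinetically and kept away from equilibrating acid.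

The strategy rests on a mapping of the skeleton onto two simple pieces. O7–C6–C5 with the carbon branch C4 on C5 has the connectivity of 2-vinyloxirane 4, whose fourth carbon is excised later. C8–C1 with the C2 carbonyl is the benzylidene malonate 3. Joining them requires only O7–C8 and C1–C5, which are the two bonds that a palladium π-allyl alkoxide zwitterion forms with a doubly activated alkene. The second malonate carbonyl is kept as a blocking group that holds C1 quaternary until the last step.

## Retrosynthetic reasoning

**17 ⇒ 15 ⇒ 14.** A carboxyl group is added back at C1 and the three acidic OH groups are benzylated. The C1–carboxyl bond is chosen because a quaternary C1 cannot enolise, so neither β-elimination of O7 nor epimerisation can occur in any earlier basic step. Both carbonyl carbons then come from 2, and all three benzyl groups fall in one hydrogenolysis. In the forward direction the hydrogenolysis has to stop at the O-benzyl groups. The decarboxylation has to place H1 cis to H5, which the strain of a trans-fused bicycle enforces.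

**14 ⇒ 13 ⇒ 12.** The lactone is opened at the acyl–oxygen bond C2–O3, and the C4–H bond is traced back to the ketone 12. Cutting C4–O3 instead would mean capture of a C4 benzylic cation, which requires acid that also threatens C8–O7. With the ketone, C4 is set by hydride addition next to the C5 stereocentre. The Felkin–Anh model (quaternary C1 anti to the nucleophile) and a chelate through O7 both predict the C4 configuration of 17. The alkoxide 13 then closes ring B with retention at C4. It can reach only the ester cis to it, so the two esters are differentiated and C1 is defined.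

**12 ⇒ 11 ⇒ 7 + 10; 10 ⇒ 9 ⇒ 8.** The C4–aryl bond is cut, so the whole syringyl unit enters late as the nucleophile 10 made from 9. This addition is deliberately not asked to set C4. The same models applied to aryl addition to 7 favour the carbinol that would lactonise to the C4 epimer of 17. Correction by acid equilibration is unattractive because of the small exo/endo energy difference and the lability of C8–O7. Both epimers of 11 are therefore merged by oxidation to 12. The forward addition has to be faster than attack on the esters and faster than lactonisation of the alkoxide.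

**7 ⇒ 6 ⇒ 5.** One carbon is added back at C4, turning the formyl group into the vinyl group of 5. The vinyl group is the latent C4 carbonyl that comes with 4 at no cost. The forward cleavage must leave the alkoxyarenes untouched and must not epimerise C5, which becomes α to a carbonyl.

**5 ⇒ 3 + 4.** The bonds O7–C8 and C1–C5 are cut. These are the only two ring A bonds whose scission gives two intact, readily available pieces: 4 holds O7, C6, C5 and the latent C4, and 3 holds C8, C1, both carbonyl carbons and the guaiacyl ring. Any other pair of cuts would require a fragment with a preformed stereocentre. The gain is ring A and both of its stereocentres from an achiral acceptor and a racemic epoxide under a chiral catalyst. The forward reaction has to deliver the 2,4-trans ring as one enantiomer.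

**3 ⇒ 1 + 2.** The C8=C1 double bond is cut by a Knoevenagel disconnection. The precursor of the key step is thus one step from purchased materials.

## Alternatives that were turned down

**Alternative 1: oxocarbenium cyclisation onto a styrene with lactone termination.**
- *Disconnection.* C5–C6 (ring A) and C4–O3 (ring B) are formed in one operation, and C8 and C1 come from a single syn-aldol. The precursor is the 1,3-dioxan-4-one A2, the methylene acetal of a syn β-hydroxy acid carrying the guaiacyl ring (as pivalate) on C8 and an (E)-styryl group with the benzyl-protected syringyl ring on C1.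
- *Forward key step.* A strong oxophilic Lewis acid opens the acetal of A2 to an oxocarbenium ion O7=C6. This attacks the styrene at C5, and the released carboxylate traps the C4 benzylic cation, giving A1, the target as guaiacyl pivalate and syringyl benzyl ether.
- *For.* Every carbon arrives at its final oxidation level, so nothing is excised and no decarboxylation is needed. An auxiliary- or catalyst-controlled aldol sets C8 and C1 dependably. The route would be about three steps shorter.
- *Against.* The oxocarbenium ion is a 2-oxonia-1,5-diene. Its oxonia-Cope rearrangement leads to an aryl-conjugated oxocarbenium ion, breaks C8–C1 and erases the aldol stereochemistry. The electron-rich benzylic ether at C8 has to survive a strong Lewis acid, which is why a deactivating pivalate is needed, and this must later be removed next to a base-sensitive lactone. C5 and C4 are decided by the geometry of a cation cascade with no independent control. C1 carries an enolisable hydrogen from the aldol onwards.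
- *Comparison.* Alternative 1 is stronger on step economy and on C8/C1 control, which is the weakest point of the chosen route. The chosen strategy offers in exchange a sequence with no cationic intermediate at a benzylic carbon, a quaternary C1 until the end, and a C4 centre set by a hydride addition of predictable sense.

**Alternative 2: carbonyl ylide annulation onto a γ-aryl butenolide.**
- *Disconnection.* C5–C6 and C1–C8 are formed, so ring A is laid across the C1=C5 double bond of the butenolide A4, (S)-5-[4-(benzyloxy)-3,5-dimethoxyphenyl]furan-2(5H)-one. A4 already contains ring B and C4. The three-atom partner C8–O7–C6 is the α-chlorobenzyl (trimethylsilyl)methyl ether A5.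
- *Forward key step.* A fluoride source removes silicon from A5. The resulting carbonyl ylide equivalent adds through its CH2 terminus to C5 and closes through its benzylic terminus onto C1, giving A3, the bis(benzyl ether) of the target.
- *For.* This is the most convergent plan: two fragments of similar size, the whole skeleton in one step, four or five steps in all. The cis ring fusion is automatic, and C5 is set anti to the C4 aryl group by the substrate. On step count and convergence it is clearly better than the chosen route.
- *Against.* The only source of chirality is the γ-carbon of A4. It is benzylic, α to oxygen and vinylogously α to the carbonyl, so a basic fluoride can deprotonate it to an aromatic 2-oxidofuran and racemise it under the conditions of the key step. A5 is an α-chloro ether of an electron-rich benzaldehyde, ionises readily and is difficult to handle. The regiochemistry of the ylide addition and the exo/endo outcome at C8 are settled in one step with nothing to tune.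
- *Comparison.* The chosen strategy is about twice as long. It offers a catalytic source of absolute configuration that does not pass through a configurationally labile centre, and it sets each stereocentre in a separate step.

**Alternative 3: malonyl radical cyclisation with oxidative lactone termination.**
- *Disconnection.* C1–C5 (ring A) and C4–O3 (ring B) are formed. The precursor A7 is the oxa-Michael adduct of the benzyl-protected (E)-syringyl cinnamyl alcohol to 3, so C8–O7 is already in place.
- *Forward key step.* One-electron oxidation of the malonate gives a C1 radical. The oxidant is a manganese-based one-electron oxidant with a copper co-oxidant, or deprotonation followed by a ferrocenium salt. The radical closes 5-exo onto C5, and the resulting C4 benzylic radical is oxidised to the cation and captured by the cis ester. The product A6 is the same compound as 14.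
- *For.* It uses the same acceptor 3 and reaches 14 in three steps from 1, instead of six in the longest line of the chosen route. It needs no alkene cleavage, no organometallic addition and no redox correction at C4. A hexenyl-type radical with a substituent at the 2-position has an intrinsic, if modest, preference for the 2,4-trans ring. The chosen route has no such built-in bias and must obtain it from a ligand.
- *Against.* Everything is relayed from C8 in A7, which is an oxa-Michael adduct. No dependable enantioselective addition of an allylic alcohol to an arylidene malonate is available. The adduct reverts by retro-oxa-Michael reaction under the basic variant of the key step, so the route is in effect racemic. A hot, acidic, oxidising medium meets an electron-rich styrene and two alkoxyarenes. C4 is fixed by cation capture without an independent control element.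
- *Comparison.* Alternative 3 is stronger on step count and on the inherent trans preference. The chosen strategy has a defined, catalytic origin of absolute configuration from racemic 4, and it controls C4 by a hydride addition.

Key step: step 2

Assumption: (R)-Tol-BINAP is written as the hand of the ligand that leads to (2R,4R)-5. The sense of induction cannot be predicted with confidence and has to be assigned in the first run, and the (S) ligand is used if it proves to be reversed.

## Route

**Step 1**
Reactants: 1 4-benzyloxy-3-methoxybenzaldehyde; 2 dibenzyl malonate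
Product: 3 dibenzyl 2-[4-(benzyloxy)-3-methoxybenzylidene]malonate
Conditions: piperidine (cat.), AcOH (cat.), toluene, reflux, Dean–Stark trap
Reagents that add atoms: none
Why: Knoevenagel condensation of a non-enolisable aldehyde, driven by azeotropic removal of water; the two esters are identical, so the alkene has no geometric isomers.

**Step 2**
Reactants: 3 dibenzyl 2-[4-(benzyloxy)-3-methoxybenzylidene]malonate; 4 racemic 2-vinyloxirane
Product: 5 dibenzyl (2R,4R)-2-[4-(benzyloxy)-3-methoxyphenyl]-4-ethenyloxolane-3,3-dicarboxylate (2,4-trans)
Conditions: Pd2(dba)3·CHCl3 (2.5 mol %), (R)-Tol-BINAP (6 mol %), THF, 0 °C to rt, 4 (2 equiv) added slowly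
Reagents that add atoms: none
Why: Zerovalent palladium opens 4 with inversion to a zwitterionic π-allyl complex of divalent palladium that carries a primary alkoxide, and π–σ–π isomerisation through the unsubstituted allyl terminus lets both enantiomers of 4 converge on the same pair of interconverting complexes. The alkoxide adds reversibly to the benzylidene carbon of 3 (O7–C8), and the malonate anion then attacks the internal allyl carbon anti to the metal (C1–C5), which closes ring A in a 5-exo mode, the 7-endo attack at the terminal carbon being disfavoured, and returns zerovalent palladium. The closest known reaction type is the palladium-catalysed formal (3+2) cycloaddition of vinyl epoxides with doubly activated alkenes, including enantioselective versions with chiral bisphosphines. C5 is controlled by the ligand, which decides which face of the equilibrating allyl unit is alkylated in the irreversible C–C bond formation. C8 is fixed in the same transition state, since the oxa-Michael adducts epimeric at C8 interconvert (Curtin–Hammett); allylic strain should keep H8 in the plane of the malonate enolate, place the aryl group pseudo-equatorial and leave the allyl unit over the ester that is not flanked by the aryl group, which corresponds to the 2,4-trans ring. The step needs O-attack before C-attack (the acceptor has no acidic C–H that could alkylate the allyl complex directly), branched regioselectivity (secured by the five-membered tether) and trans and enantio selectivity (the task of the ligand). C1 carries two identical esters and is not a stereocentre here, so the later ring fusion needs no control at this stage.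

**Step 3**
Reactants: 5 dibenzyl (2R,4R)-2-[4-(benzyloxy)-3-methoxyphenyl]-4-ethenyloxolane-3,3-dicarboxylate
Product: 7 dibenzyl (2R,4R)-2-[4-(benzyloxy)-3-methoxyphenyl]-4-formyloxolane-3,3-dicarboxylate, via ozonide 6 (not isolated)
Conditions: O3, CH2Cl2, −78 °C (Sudan Red 7B as end-point indicator); PPh3, −78 °C to rt
Reagents that add atoms: ozone, [O-][O+]=O
Why: Ozonolysis with reductive work-up; at −78 °C with an indicator dye the monosubstituted alkene should be consumed before the alkoxyarenes, and the neutral phosphine reduction of 6 avoids epimerisation of C5, now α to the aldehyde.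

**Step 4**
Reactants: 8 4-bromo-2,6-dimethoxyphenol
Product: 9 2-(benzyloxy)-5-bromo-1,3-dimethoxybenzene
Conditions: BnBr, K2CO3, DMF, rt
Reagents that add atoms: benzyl bromide, BrCc1ccccc1
Why: Williamson etherification of the phenol, which masks the acidic OH before the organomagnesium reagent is made and matches the other benzyl groups for one final cleavage.

**Step 5**
Reactants: 7 dibenzyl (2R,4R)-2-[4-(benzyloxy)-3-methoxyphenyl]-4-formyloxolane-3,3-dicarboxylate; 9 2-(benzyloxy)-5-bromo-1,3-dimethoxybenzene
Product: 11 dibenzyl (2R,4R)-4-{[4-(benzyloxy)-3,5-dimethoxyphenyl](hydroxy)methyl}-2-[4-(benzyloxy)-3-methoxyphenyl]oxolane-3,3-dicarboxylate (both carbinol epimers), via arylmagnesium bromide 10 (not isolated)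
Conditions: 9, Mg, cat. I2, THF, 45 °C; then 7, THF, −78 °C; AcOH quench at −78 °C
Reagents that add atoms: none
Why: Grignard addition to the aldehyde at −78 °C, which should be far faster than attack on the hindered geminal benzyl esters; the cold acidic quench is meant to protonate the alkoxide before it can lactonise. The carbinol configuration is left uncontrolled on purpose, because it is erased in step 6.

**Step 6**
Reactants: 11 dibenzyl (2R,4R)-4-{[4-(benzyloxy)-3,5-dimethoxyphenyl](hydroxy)methyl}-2-[4-(benzyloxy)-3-methoxyphenyl]oxolane-3,3-dicarboxylate (both carbinol epimers)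
Product: 12 dibenzyl (2R,4R)-4-[4-(benzyloxy)-3,5-dimethoxybenzoyl]-2-[4-(benzyloxy)-3-methoxyphenyl]oxolane-3,3-dicarboxylate
Conditions: Dess–Martin periodinane, CH2Cl2, 0 °C to rt
Reagents that add atoms: none
Why: Dess–Martin oxidation of a secondary benzylic alcohol under nearly neutral conditions; both epimers converge on one ketone, and the mild medium should leave C5 (α to the new ketone, β to O7) untouched.

**Step 7**
Reactants: 12 dibenzyl (2R,4R)-4-[4-(benzyloxy)-3,5-dimethoxybenzoyl]-2-[4-(benzyloxy)-3-methoxyphenyl]oxolane-3,3-dicarboxylate
Product: 14 benzyl (1S,4S,5R,8R)-8-[4-(benzyloxy)-3-methoxyphenyl]-4-[4-(benzyloxy)-3,5-dimethoxyphenyl]-2-oxo-3,7-dioxabicyclo[3.3.0]octane-1-carboxylate, via lithium alkoxide 13 (not isolated)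
Conditions: LiBH(s-Bu)3 (1.1 equiv), THF, −78 °C, then 0 °C; AcOH quench
Reagents that add atoms: none
Why: Felkin–Anh reduction in which the quaternary C1 lies anti to the incoming hydride and the hydride passes H5 (a lithium chelate between the ketone oxygen and O7 predicts the same face), which should give the (S)-alkoxide 13. On warming, 13 undergoes intramolecular acyl substitution on the only ester it can reach, the one cis to it, which closes ring B with retention at C4 and at the same time defines C1.

**Step 8**
Reactants: 14 benzyl (1S,4S,5R,8R)-8-[4-(benzyloxy)-3-methoxyphenyl]-4-[4-(benzyloxy)-3,5-dimethoxyphenyl]-2-oxo-3,7-dioxabicyclo[3.3.0]octane-1-carboxylate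
Product: 15 (1S,4S,5R,8R)-4-(4-hydroxy-3,5-dimethoxyphenyl)-8-(4-hydroxy-3-methoxyphenyl)-2-oxo-3,7-dioxabicyclo[3.3.0]octane-1-carboxylic acid
Conditions: H2 (1 atm), 10% Pd/C, EtOAc, rt, stopped after uptake of 3 equiv
Reagents that add atoms: none
Why: Catalytic hydrogenolysis of two aryl benzyl ethers and one benzyl ester under neutral conditions; these primary benzylic C–O bonds should cleave well before the hindered secondary ring bonds C8–O7 and C4–O3.

**Step 9**
Reactants: 15 (1S,4S,5R,8R)-4-(4-hydroxy-3,5-dimethoxyphenyl)-8-(4-hydroxy-3-methoxyphenyl)-2-oxo-3,7-dioxabicyclo[3.3.0]octane-1-carboxylic acid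
Product: 17 (1S,4S,5R,8S)-4-(4-hydroxy-3,5-dimethoxyphenyl)-8-(4-hydroxy-3-methoxyphenyl)-3,7-dioxabicyclo[3.3.0]octan-2-one, via lactone enol 16 (not isolated)
Conditions: 1,4-dioxane, 100 °C, under argon
Reagents that add atoms: none
Why: Thermal decarboxylation of a malonic-type acid through a six-membered transition state to the enol 16, which is protonated at C1; only the cis-fused bicycle is accessible without severe strain, so H1 should end up cis to H5, and the neutral medium avoids an enolate that could expel O7.

## Compound list

1 | 4-benzyloxy-3-methoxybenzaldehyde | O=Cc1ccc(OCc2ccccc2)c(OC)c1 | starting material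
2 | dibenzyl malonate | O=C(CC(=O)OCc1ccccc1)OCc1ccccc1 | starting material
3 | dibenzyl 2-[4-(benzyloxy)-3-methoxybenzylidene]malonate | O=C(OCc1ccccc1)C(=Cc1ccc(OCc2ccccc2)c(OC)c1)C(=O)OCc1ccccc1 | intermediate
4 | 2-vinyloxirane (butadiene monoxide), racemic | C=CC1CO1 | starting material
5 | dibenzyl (2R,4R)-2-[4-(benzyloxy)-3-methoxyphenyl]-4-ethenyloxolane-3,3-dicarboxylate | COc1cc(ccc1OCc1ccccc1)[C@H]1OC[C@H](C=C)C1(C(=O)OCc1ccccc1)C(=O)OCc1ccccc1 | intermediate
6 | dibenzyl (2R,4R)-2-[4-(benzyloxy)-3-methoxyphenyl]-4-(1,2,4-trioxolan-3-yl)oxolane-3,3-dicarboxylate (trioxolane carbon undefined) | COc1cc(ccc1OCc1ccccc1)[C@H]1OC[C@H](C2OOCO2)C1(C(=O)OCc1ccccc1)C(=O)OCc1ccccc1 | intermediate (not isolated)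
7 | dibenzyl (2R,4R)-2-[4-(benzyloxy)-3-methoxyphenyl]-4-formyloxolane-3,3-dicarboxylate | COc1cc(ccc1OCc1ccccc1)[C@H]1OC[C@H](C=O)C1(C(=O)OCc1ccccc1)C(=O)OCc1ccccc1 | intermediate
8 | 4-bromo-2,6-dimethoxyphenol | COc1cc(Br)cc(OC)c1O | starting material
9 | 2-(benzyloxy)-5-bromo-1,3-dimethoxybenzene | COc1cc(Br)cc(OC)c1OCc1ccccc1 | intermediate
10 | [4-(benzyloxy)-3,5-dimethoxyphenyl]magnesium bromide | COc1cc([Mg]Br)cc(OC)c1OCc1ccccc1 | intermediate (not isolated)
11 | dibenzyl (2R,4R)-4-{[4-(benzyloxy)-3,5-dimethoxyphenyl](hydroxy)methyl}-2-[4-(benzyloxy)-3-methoxyphenyl]oxolane-3,3-dicarboxylate, both carbinol epimers | COc1cc(ccc1OCc1ccccc1)[C@H]1OC[C@H](C(O)c2cc(OC)c(OCc3ccccc3)c(OC)c2)C1(C(=O)OCc1ccccc1)C(=O)OCc1ccccc1 | intermediate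
12 | dibenzyl (2R,4R)-4-[4-(benzyloxy)-3,5-dimethoxybenzoyl]-2-[4-(benzyloxy)-3-methoxyphenyl]oxolane-3,3-dicarboxylate | COc1cc(ccc1OCc1ccccc1)[C@H]1OC[C@H](C(=O)c2cc(OC)c(OCc3ccccc3)c(OC)c2)C1(C(=O)OCc1ccccc1)C(=O)OCc1ccccc1 | intermediate
13 | dibenzyl (2R,4R)-4-{(S)-[4-(benzyloxy)-3,5-dimethoxyphenyl](lithiooxy)methyl}-2-[4-(benzyloxy)-3-methoxyphenyl]oxolane-3,3-dicarboxylate | COc1cc(ccc1OCc1ccccc1)[C@H]1OC[C@H]([C@H](O[Li])c2cc(OC)c(OCc3ccccc3)c(OC)c2)C1(C(=O)OCc1ccccc1)C(=O)OCc1ccccc1 | intermediate (not isolated)
14 | benzyl (1S,4S,5R,8R)-8-[4-(benzyloxy)-3-methoxyphenyl]-4-[4-(benzyloxy)-3,5-dimethoxyphenyl]-2-oxo-3,7-dioxabicyclo[3.3.0]octane-1-carboxylate | COc1cc([C@H]2OC[C@H]3[C@]2(C(=O)OCc2ccccc2)C(=O)O[C@@H]3c2cc(OC)c(OCc3ccccc3)c(OC)c2)ccc1OCc1ccccc1 | intermediate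
15 | (1S,4S,5R,8R)-4-(4-hydroxy-3,5-dimethoxyphenyl)-8-(4-hydroxy-3-methoxyphenyl)-2-oxo-3,7-dioxabicyclo[3.3.0]octane-1-carboxylic acid | COc1cc([C@H]2OC[C@H]3[C@]2(C(=O)O)C(=O)O[C@@H]3c2cc(OC)c(O)c(OC)c2)ccc1O | intermediate
16 | (4S,5R,8R)-2-hydroxy-4-(4-hydroxy-3,5-dimethoxyphenyl)-8-(4-hydroxy-3-methoxyphenyl)-3,7-dioxabicyclo[3.3.0]oct-1-ene (enol of 17) | COc1cc([C@H]2OC[C@H]3C2=C(O)O[C@@H]3c2cc(OC)c(O)c(OC)c2)ccc1O | intermediate (not isolated)
17 | (1S,4S,5R,8S)-4-(4-hydroxy-3,5-dimethoxyphenyl)-8-(4-hydroxy-3-methoxyphenyl)-3,7-dioxabicyclo[3.3.0]octan-2-one | COc1cc([C@H]2OC[C@H]3[C@@H]2C(=O)O[C@@H]3c2cc(OC)c(O)c(OC)c2)ccc1O | target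

## Step count and the least certain steps

Total step count: 9. Longest linear sequence: 8 steps (steps 1, 2, 3, 5, 6, 7, 8, 9, from 1); step 4 is a one-step side branch.

**Step 2 (key step).** Two things are most likely to go wrong. The electron-rich benzylidene malonate may be too weak an acceptor for the alkoxide, so that the zwitterion is lost by isomerisation or oligomerisation before the C–C bond forms. The ligand may also discriminate poorly between the cis and trans ring closures, or between the enantiomeric pathways, because the aryl group lies far from the metal.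

The fallback sets out from 1 and 4 and comes back at 5. Aldehyde 1 is condensed with Meldrum's acid to 5-[4-(benzyloxy)-3-methoxybenzylidene]-2,2-dimethyl-1,3-dioxane-4,6-dione F1, an acceptor that is more electrophilic by many orders of magnitude. The same palladium catalyst with 4 should then give the spiro adduct (1R,4R)-1-[4-(benzyloxy)-3-methoxyphenyl]-4-ethenyl-8,8-dimethyl-2,7,9-trioxaspiro[4.5]decane-6,10-dione F2, and the 2,4-trans isomer is separated at this stage by chromatography or crystallisation. Opening of the dioxanedione with sodium benzyloxide in THF, with loss of acetone, gives the half ester (2R,4R)-3-(benzyloxycarbonyl)-2-[4-(benzyloxy)-3-methoxyphenyl]-4-ethenyloxolane-3-carboxylic acid F3 as its sodium salt. Alkylation of the salt with benzyl bromide in the same flask returns 5.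

**Step 5.** The main danger is premature lactonisation of the magnesium alkoxide onto the cis ester. This would freeze C4 as an uncontrolled epimer mixture, expected to lean towards the wrong one, and remove the alcohol needed for the oxidation. Enolisation of the aldehyde with β-elimination of O7 is a smaller risk.

The fallback sets out from 7 and comes back at 12. Pinnick oxidation (NaClO2, NaH2PO4, 2-methyl-2-butene, t-BuOH/H2O) gives (3R,5R)-4,4-bis[(benzyloxy)carbonyl]-5-[4-(benzyloxy)-3-methoxyphenyl]oxolane-3-carboxylic acid F4. Coupling with N,O-dimethylhydroxylamine hydrochloride (EDC·HCl, N-methylmorpholine, CH2Cl2) gives the Weinreb amide dibenzyl (2R,4R)-2-[4-(benzyloxy)-3-methoxyphenyl]-4-[methoxy(methyl)carbamoyl]oxolane-3,3-dicarboxylate F5. Addition of 10 at 0 °C then gives 12 directly through a chelated tetrahedral intermediate, and no alkoxide able to lactonise is ever formed.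

**Step 7.** The hydride addition may show insufficient facial selectivity if the substrate bias is weaker than the models suggest. Ring closure of the alkoxide may also be incomplete, and the new lactone may be attacked by excess hydride.

The fallback sets out from 12 and comes back at 14. Catalyst-controlled transfer hydrogenation with RuCl(p-cymene)[(S,S)-TsDPEN] in HCO2H/Et3N should, by analogy with simple aryl alkyl ketones, give dibenzyl (2R,4R)-4-{(S)-[4-(benzyloxy)-3,5-dimethoxyphenyl](hydroxy)methyl}-2-[4-(benzyloxy)-3-methoxyphenyl]oxolane-3,3-dicarboxylate F6. This is isolated and then closed to 14 in a separate step with catalytic DBU in toluene, so that reduction and lactonisation are no longer coupled.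

**Step 8.** Hydrogenolysis may run on into the ring benzylic bonds C8–O7 or C4–O3. The free carboxylic acid and the para-phenols would promote this as they are unveiled.

The fallback sets out from 14 and comes back at 17 without hydrogen. Heating 14 with LiCl in wet DMSO at about 110 °C removes the ester benzyl group by chloride attack and the carboxyl group by loss of CO2. This gives (1S,4S,5R,8S)-8-[4-(benzyloxy)-3-methoxyphenyl]-4-[4-(benzyloxy)-3,5-dimethoxyphenyl]-3,7-dioxabicyclo[3.3.0]octan-2-one F7. The two aryl benzyl ethers are then cleaved with BCl3 and pentamethylbenzene in CH2Cl2 at −78 °C to give 17.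

## Further compounds

F1 | step 2 | 5-[4-(benzyloxy)-3-methoxybenzylidene]-2,2-dimethyl-1,3-dioxane-4,6-dione | COc1cc(C=C2C(=O)OC(C)(C)OC2=O)ccc1OCc1ccccc1
F2 | step 2 | (1R,4R)-1-[4-(benzyloxy)-3-methoxyphenyl]-4-ethenyl-8,8-dimethyl-2,7,9-trioxaspiro[4.5]decane-6,10-dione | COc1cc(ccc1OCc1ccccc1)[C@H]1OC[C@H](C=C)C12C(=O)OC(C)(C)OC2=O
F3 | step 2 | (2R,4R)-3-(benzyloxycarbonyl)-2-[4-(benzyloxy)-3-methoxyphenyl]-4-ethenyloxolane-3-carboxylic acid (C3 undefined) | COc1cc(ccc1OCc1ccccc1)[C@H]1OC[C@H](C=C)C1(C(=O)O)C(=O)OCc1ccccc1
F4 | step 5 | (3R,5R)-4,4-bis[(benzyloxy)carbonyl]-5-[4-(benzyloxy)-3-methoxyphenyl]oxolane-3-carboxylic acid | COc1cc(ccc1OCc1ccccc1)[C@H]1OC[C@H](C(=O)O)C1(C(=O)OCc1ccccc1)C(=O)OCc1ccccc1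
F5 | step 5 | dibenzyl (2R,4R)-2-[4-(benzyloxy)-3-methoxyphenyl]-4-[methoxy(methyl)carbamoyl]oxolane-3,3-dicarboxylate | COc1cc(ccc1OCc1ccccc1)[C@H]1OC[C@H](C(=O)N(C)OC)C1(C(=O)OCc1ccccc1)C(=O)OCc1ccccc1
F6 | step 7 | dibenzyl (2R,4R)-4-{(S)-[4-(benzyloxy)-3,5-dimethoxyphenyl](hydroxy)methyl}-2-[4-(benzyloxy)-3-methoxyphenyl]oxolane-3,3-dicarboxylate | COc1cc(ccc1OCc1ccccc1)[C@H]1OC[C@H]([C@H](O)c2cc(OC)c(OCc3ccccc3)c(OC)c2)C1(C(=O)OCc1ccccc1)C(=O)OCc1ccccc1
F7 | step 8 | (1S,4S,5R,8S)-8-[4-(benzyloxy)-3-methoxyphenyl]-4-[4-(benzyloxy)-3,5-dimethoxyphenyl]-3,7-dioxabicyclo[3.3.0]octan-2-one | COc1cc(ccc1OCc1ccccc1)[C@H]1OC[C@H]2[C@@H]1C(=O)O[C@@H]2c1cc(OC)c(OCc2ccccc2)c(OC)c1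
A1 | alternative 1 | (1S,4S,5R,8S)-4-[4-(benzyloxy)-3,5-dimethoxyphenyl]-8-[3-methoxy-4-(pivaloyloxy)phenyl]-3,7-dioxabicyclo[3.3.0]octan-2-one | CC(C)(C)C(=O)Oc1ccc(cc1OC)[C@H]1OC[C@H]2[C@@H]1C(=O)O[C@@H]2c1cc(OC)c(OCc2ccccc2)c(OC)c1
A2 | alternative 1 | cis-5-{(E)-2-[4-(benzyloxy)-3,5-dimethoxyphenyl]ethenyl}-6-[3-methoxy-4-(pivaloyloxy)phenyl]-1,3-dioxan-4-one | CC(C)(C)C(=O)Oc1ccc(cc1OC)[C@H]1OCOC(=O)[C@H]1/C=C/c1cc(OC)c(OCc2ccccc2)c(OC)c1
A3 | alternative 2 | (1S,4S,5R,8S)-8-[4-(benzyloxy)-3-methoxyphenyl]-4-[4-(benzyloxy)-3,5-dimethoxyphenyl]-3,7-dioxabicyclo[3.3.0]octan-2-one | COc1cc(ccc1OCc1ccccc1)[C@H]1OC[C@H]2[C@@H]1C(=O)O[C@@H]2c1cc(OC)c(OCc2ccccc2)c(OC)c1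
A4 | alternative 2 | (S)-5-[4-(benzyloxy)-3,5-dimethoxyphenyl]furan-2(5H)-one | O=C1O[C@@H](C=C1)c1cc(OC)c(OCc2ccccc2)c(OC)c1
A5 | alternative 2 | {[chloro(4-benzyloxy-3-methoxyphenyl)methoxy]methyl}trimethylsilane | COc1cc(ccc1OCc1ccccc1)C(Cl)OC[Si](C)(C)C
A6 | alternative 3 | benzyl (1S,4S,5R,8R)-8-[4-(benzyloxy)-3-methoxyphenyl]-4-[4-(benzyloxy)-3,5-dimethoxyphenyl]-2-oxo-3,7-dioxabicyclo[3.3.0]octane-1-carboxylate (identical with 14) | COc1cc(ccc1OCc1ccccc1)[C@H]1OC[C@H]2[C@]1(C(=O)OCc1ccccc1)C(=O)O[C@@H]2c1cc(OC)c(OCc2ccccc2)c(OC)c1
A7 | alternative 3 | dibenzyl 2-{(S)-[4-(benzyloxy)-3-methoxyphenyl][(E)-3-(4-benzyloxy-3,5-dimethoxyphenyl)prop-2-enyloxy]methyl}malonate | COc1cc(ccc1OCc1ccccc1)[C@@H](OC/C=C/c1cc(OC)c(OCc2ccccc2)c(OC)c1)C(C(=O)OCc1ccccc1)C(=O)OCc1ccccc1
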